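The flavanone is cut at C2–C1′, the bond between pyranone ring C and aryl ring B. C2, the only stereocentre, is β to the C4 ketone and bound to O1. In the flat, oxidised form of ring C (a chromone, C2=C3–C4=O) it is therefore a prochiral acceptor carbon. A rhodium/chiral-diene-catalysed 1,4-addition of the complete ring-B boronic acid to the complete 8-prenylchromone joins the halves, forms C2–C1′ and sets (2S) in one operation. Both precursors are achiral. The chromone receives its C8 prenyl by a Claisen–Cope relay from O5, and the boronic acid its C2′ prenyl by metalation between OMe and Br. Acid then removes three MOM groups.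

Key step: step 8

Remark: 5,7-dihydroxychromone and 4-bromo-2-methoxyphenol are taken as catalogue compounds; the (S,S)-diene is assigned by analogy with cyclic enones, and its antipode would serve if the sense of induction were opposite.

Step 1
Reactants: 1 5,7-dihydroxy-4H-chromen-4-one
Product: 2 5-hydroxy-7-(methoxymethoxy)-4H-chromen-4-one
Conditions: MOMCl (1.1 equiv), K2CO3, acetone, 0 °C to rt
Reagents that add atoms: chloromethyl methyl ether (MOMCl), COCCl
Why: Williamson-type O-alkylation; the 7-OH is the free and more acidic phenol, while the 5-OH is held in a hydrogen bond to C4=O, so one equivalent of MOMCl should react at O7 only.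

Step 2
Reactants: 2 5-hydroxy-7-(methoxymethoxy)-4H-chromen-4-one
Product: 3 7-(methoxymethoxy)-5-[(3-methylbut-2-en-1-yl)oxy]-4H-chromen-4-one
Conditions: prenyl bromide (1.5 equiv), K2CO3, acetone, reflux
Reagents that add atoms: prenyl bromide (1-bromo-3-methylbut-2-ene), CC(C)=CCBr
Why: Williamson ether synthesis; with O7 masked, the chelated 5-OH is the only nucleophile left, and heating with a reactive allylic bromide should overcome the hydrogen bond.

Step 3
Reactants: 3 7-(methoxymethoxy)-5-[(3-methylbut-2-en-1-yl)oxy]-4H-chromen-4-one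
Product: 6 5-hydroxy-7-(methoxymethoxy)-8-(3-methylbut-2-en-1-yl)-4H-chromen-4-one, via ortho-dienone 4 (not isolated), via para-dienone 5 (not isolated)
Conditions: Eu(fod)3 (10 mol %), NaHCO3, PhCl, 85 °C
Reagents that add atoms: none
Why: Tandem aromatic Claisen–Cope (para-Claisen) rearrangement; Eu(III) bound to C4=O/O5 accelerates the [3,3] shift to C6, the only open ortho position, and the resulting reverse-prenyl dienone relays the chain by a second [3,3] shift to C8 as a normal prenyl group before tautomerising to the chelated phenol.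

Step 4
Reactants: 6 5-hydroxy-7-(methoxymethoxy)-8-(3-methylbut-2-en-1-yl)-4H-chromen-4-one
Product: 8 5,7-bis(methoxymethoxy)-8-(3-methylbut-2-en-1-yl)-4H-chromen-4-one, via sodium phenoxide 7 (not isolated)
Conditions: NaH, DMF, 0 °C; MOMCl, 0 °C to rt
Reagents that add atoms: chloromethyl methyl ether (MOMCl), COCCl
Why: Williamson-type O-alkylation; irreversible deprotonation breaks the 5-OH···O=C4 chelate, and the phenoxide is trapped by the very reactive MOMCl.

Step 5
Reactants: 9 4-bromo-2-methoxyphenol
Product: 10 4-bromo-2-methoxy-1-(methoxymethoxy)benzene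
Conditions: MOMCl (1.2 equiv), K2CO3, acetone, rt
Reagents that add atoms: chloromethyl methyl ether (MOMCl), COCCl
Why: Williamson-type O-alkylation; the MOM acetal withstands LDA and n-BuLi and leaves in the same final operation as the ring-A groups.

Step 6
Reactants: 10 4-bromo-2-methoxy-1-(methoxymethoxy)benzene
Product: 13 1-bromo-3-methoxy-4-(methoxymethoxy)-2-(3-methylbut-2-en-1-yl)benzene, via aryllithium 11 (not isolated), via arylcopper 12 (not isolated)
Conditions: LDA (1.1 equiv), THF, −78 °C; CuBr·SMe2 (1.1 equiv), −78 °C; prenyl bromide, −78 to 0 °C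
Reagents that add atoms: prenyl bromide (1-bromo-3-methylbut-2-ene), CC(C)=CCBr
Why: Directed ortho-metalation followed by copper-mediated allylation; LDA removes only the C–H flanked by OMe and Br, since it is too weak a base for the position next to OMOM alone, copper stops loss of LiBr, and the bulky arylcopper should attack the primary terminus of prenyl bromide (SN2).

Step 7
Reactants: 13 1-bromo-3-methoxy-4-(methoxymethoxy)-2-(3-methylbut-2-en-1-yl)benzene
Product: 16 [3-methoxy-4-(methoxymethoxy)-2-(3-methylbut-2-en-1-yl)phenyl]boronic acid, via aryllithium 14 (not isolated), via lithium arylborate 15 (not isolated)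
Conditions: B(OiPr)3 (1.3 equiv), THF/toluene, −78 °C, then n-BuLi (1.1 equiv); to −20 °C; 1 M HCl to pH 5–6, 0 °C
Reagents that add atoms: triisopropyl borate, CC(C)OB(OC(C)C)OC(C)C; water, O
Why: Bromine–lithium exchange with in situ borate quench; exchange is far faster than deprotonation of the benzylic/allylic CH2, the aryllithium is trapped as it forms, and the cold, weakly acidic hydrolysis spares the MOM acetal.

Step 8
Reactants: 8 5,7-bis(methoxymethoxy)-8-(3-methylbut-2-en-1-yl)-4H-chromen-4-one; 16 [3-methoxy-4-(methoxymethoxy)-2-(3-methylbut-2-en-1-yl)phenyl]boronic acid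
Product: 17 (2S)-2-[3-methoxy-4-(methoxymethoxy)-2-(3-methylbut-2-en-1-yl)phenyl]-5,7-bis(methoxymethoxy)-8-(3-methylbut-2-en-1-yl)-2,3-dihydro-4H-chromen-4-one
Conditions: 16 (2.0 equiv), [RhCl(C2H4)2]2 (2.5 mol %), (S,S)-Ph-bod* [(1S,4S)-2,5-diphenylbicyclo[2.2.2]octa-2,5-diene, 5.5 mol %], aq KOH (10 mol %), degassed toluene/H2O (10:1), 60 °C
Reagents that add atoms: none
Why: Hayashi–Miyaura asymmetric 1,4-addition, a reaction type established for arylboronic acids and chromones: the Rh(I)–OH/diene complex transmetalates with 16 to an aryl–rhodium species, the C2=C3 bond of 8 binds and inserts so that the aryl group lands on C2, and water protonates the oxa-π-allyl rhodium enolate at C3, releasing 17 and returning Rh–OH. No ring is closed; the step converts the planar pyranone ring C into the chromanone ring. The new stereocentre C2 is controlled by the C2-symmetric diene alone, whose phenyl groups leave open only the quadrant in which 8 presents the Re face of C2, which should give (2S). 1,4- over 1,2-addition is secured by the soft aryl–rhodium nucleophile, the 5-OMOM group flanking C4=O and the toluene medium, and the two trisubstituted, unactivated prenyl alkenes should neither insert nor displace the chelating diene. O5 is masked because a free 5-OH/C4=O pair would bind rhodium like an acac ligand and slow transmetalation. Only catalytic base is present, so retro-oxa-Michael opening of ring C, the racemisation path of flavanones, is avoided, and two equivalents of 16 offset protodeboronation of the hindered, electron-rich boronic acid.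

Step 9
Reactants: 17 (2S)-2-[3-methoxy-4-(methoxymethoxy)-2-(3-methylbut-2-en-1-yl)phenyl]-5,7-bis(methoxymethoxy)-8-(3-methylbut-2-en-1-yl)-2,3-dihydro-4H-chromen-4-one
Product: 18 (2S)-5,7-dihydroxy-2-[4-hydroxy-3-methoxy-2-(3-methylbut-2-en-1-yl)phenyl]-8-(3-methylbut-2-en-1-yl)-2,3-dihydro-4H-chromen-4-one (target)
Conditions: HCl (1 M in MeOH), 40 °C
Reagents that add atoms: none
Why: Acid-catalysed transacetalisation of the three aryl MOM acetals to methanol; C2 is untouched because flavanones racemise by base-induced ring opening, and the low acid strength and temperature should keep the C8 prenyl group from closing a chroman ring onto the 7-OH.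

Compound list
1 | 5,7-dihydroxy-4H-chromen-4-one | O=c1ccoc2cc(O)cc(O)c12 | starting material
2 | 5-hydroxy-7-(methoxymethoxy)-4H-chromen-4-one | O=c1ccoc2cc(OCOC)cc(O)c12 | intermediate
3 | 7-(methoxymethoxy)-5-[(3-methylbut-2-en-1-yl)oxy]-4H-chromen-4-one | O=c1ccoc2cc(OCOC)cc(OCC=C(C)C)c12 | intermediate
4 | ortho-dienone: racemic 7-(methoxymethoxy)-6-(2-methylbut-3-en-2-yl)-4H-chromene-4,5(6H)-dione | O=C1C(C(C)(C)C=C)C(OCOC)=CC2=C1C(=O)C=CO2 | intermediate
5 | para-dienone: racemic 7-(methoxymethoxy)-8-(3-methylbut-2-en-1-yl)-4H-chromene-4,5(8H)-dione | O=C1C=C(OCOC)C(CC=C(C)C)C2=C1C(=O)C=CO2 | intermediate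
6 | 5-hydroxy-7-(methoxymethoxy)-8-(3-methylbut-2-en-1-yl)-4H-chromen-4-one | O=c1ccoc2c(CC=C(C)C)c(OCOC)cc(O)c12 | intermediate
7 | sodium 7-(methoxymethoxy)-8-(3-methylbut-2-en-1-yl)-4-oxo-4H-chromen-5-olate | [Na+].[O-]c1cc(OCOC)c(CC=C(C)C)c2occc(=O)c12 | intermediate
8 | 5,7-bis(methoxymethoxy)-8-(3-methylbut-2-en-1-yl)-4H-chromen-4-one | O=c1ccoc2c(CC=C(C)C)c(OCOC)cc(OCOC)c12 | intermediate
9 | 4-bromo-2-methoxyphenol | COc1cc(Br)ccc1O | starting material
10 | 4-bromo-2-methoxy-1-(methoxymethoxy)benzene | COCOc1ccc(Br)cc1OC | intermediate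
11 | [6-bromo-2-methoxy-3-(methoxymethoxy)phenyl]lithium | COCOc1ccc(Br)c([Li])c1OC | intermediate
12 | [6-bromo-2-methoxy-3-(methoxymethoxy)phenyl]copper | COCOc1ccc(Br)c([Cu])c1OC | intermediate
13 | 1-bromo-3-methoxy-4-(methoxymethoxy)-2-(3-methylbut-2-en-1-yl)benzene | COCOc1ccc(Br)c(CC=C(C)C)c1OC | intermediate
14 | [3-methoxy-4-(methoxymethoxy)-2-(3-methylbut-2-en-1-yl)phenyl]lithium | COCOc1ccc([Li])c(CC=C(C)C)c1OC | intermediate
15 | lithium triisopropoxy[3-methoxy-4-(methoxymethoxy)-2-(3-methylbut-2-en-1-yl)phenyl]borate | [Li+].COCOc1ccc([B-](OC(C)C)(OC(C)C)OC(C)C)c(CC=C(C)C)c1OC | intermediate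
16 | [3-methoxy-4-(methoxymethoxy)-2-(3-methylbut-2-en-1-yl)phenyl]boronic acid | COCOc1ccc(B(O)O)c(CC=C(C)C)c1OC | intermediate
17 | (2S)-2-[3-methoxy-4-(methoxymethoxy)-2-(3-methylbut-2-en-1-yl)phenyl]-5,7-bis(methoxymethoxy)-8-(3-methylbut-2-en-1-yl)-2,3-dihydro-4H-chromen-4-one | COCOc1ccc([C@@H]2CC(=O)c3c(OCOC)cc(OCOC)c(CC=C(C)C)c3O2)c(CC=C(C)C)c1OC | intermediate
18 | (2S)-5,7-dihydroxy-2-[4-hydroxy-3-methoxy-2-(3-methylbut-2-en-1-yl)phenyl]-8-(3-methylbut-2-en-1-yl)-2,3-dihydro-4H-chromen-4-one | COc1c(O)ccc([C@@H]2CC(=O)c3c(O)cc(O)c(CC=C(C)C)c3O2)c1CC=C(C)C | target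

Total step count: 9
Longest linear sequence: 6 (steps 1, 2, 3, 4, 8, 9)

Steps most likely to fail

**Step 8.**
- **What may go wrong:** transmetalation and insertion of the ortho-prenylated, buttressed aryl group into an electron-rich chromone may be slow. Protodeboronation or 1,4-rhodium migration into the prenyl chain could then outrun C–C bond formation, or facial selectivity could erode.
- **Fallback:** the same bond is formed, but stereocontrol moves from the bond formation to a resolution. It sets out from bromide 13 and chromone 8. Bromine–lithium exchange on 13 (n-BuLi, THF, −78 °C) gives aryllithium 14, and CuBr·SMe2 converts it into the arylcopper reagent F1. In the presence of TMSCl this adds to C2 of 8 to give the racemic 4-(trimethylsilyloxy)-2H-chromene F2. Dilute acid hydrolyses F2 to the racemic flavanone F3. Kinetic resolution follows by asymmetric transfer hydrogenation [Cp*RhCl((R,R)-TsDPEN), HCO2H/Et3N], which leaves alkenes alone. It should reduce the (2R)-ketone to the cis-(2R,4R)-flavan-4-ol F4 and leave the (2S)-ketone. After chromatography this ketone is 17, where the route is rejoined.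

**Step 6.**
- **What may go wrong:** aryllithium 11 may lose LiBr to the aryne before the slower copper transmetalation and allylation are complete. γ-Attack on prenyl bromide would install a 1,1-dimethylallyl group.
- **Fallback:** the polarity is reversed, so ring B becomes the electrophile. It sets out from 10. The same cold lithiation is quenched at once with iodine, a much faster trap, to give 1-bromo-2-iodo-3-methoxy-4-(methoxymethoxy)benzene F5. A Suzuki–Miyaura coupling of the more reactive C–I bond with one equivalent of prenylboronic acid pinacol ester follows (Pd/bulky biarylphosphine, K3PO4, THF/H2O, 40 °C). The hindered aryl group favours the primary σ-allyl palladium species, so the linear prenyl group should form. This gives 13, where the route is rejoined.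

**Step 3.**
- **What may go wrong:** ortho-dienone 4 may tautomerise to the 6-(1,1-dimethylallyl)phenol before the Cope shift. The Lewis acid may also ionise the prenyl ether, with loss of the prenyl group.
- **Fallback:** the C8–C bond is made by cross-coupling instead of the sigmatropic relay. It sets out from 2. MOM protection of O5 (NaH, MOMCl, DMF) gives 5,7-bis(methoxymethoxy)-4H-chromen-4-one F6. NIS in DMF should iodinate C8, the less hindered of the two activated positions because C6 lies between two OMOM groups, to give 8-iodo-5,7-bis(methoxymethoxy)-4H-chromen-4-one F7. Suzuki–Miyaura prenylation with prenylboronic acid pinacol ester then gives 8 directly, so steps 2–4 are replaced and the route is rejoined at 8.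

Further compounds
F1 | step 8 | [3-methoxy-4-(methoxymethoxy)-2-(3-methylbut-2-en-1-yl)phenyl]copper | COCOc1ccc([Cu])c(CC=C(C)C)c1OC
F2 | step 8 | racemic 2-[3-methoxy-4-(methoxymethoxy)-2-(3-methylbut-2-en-1-yl)phenyl]-5,7-bis(methoxymethoxy)-8-(3-methylbut-2-en-1-yl)-4-(trimethylsilyloxy)-2H-chromene | COCOc1ccc(C2C=C(O[Si](C)(C)C)c3c(OCOC)cc(OCOC)c(CC=C(C)C)c3O2)c(CC=C(C)C)c1OC
F3 | step 8 | racemic 2-[3-methoxy-4-(methoxymethoxy)-2-(3-methylbut-2-en-1-yl)phenyl]-5,7-bis(methoxymethoxy)-8-(3-methylbut-2-en-1-yl)-2,3-dihydro-4H-chromen-4-one | COCOc1ccc(C2CC(=O)c3c(OCOC)cc(OCOC)c(CC=C(C)C)c3O2)c(CC=C(C)C)c1OC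
F4 | step 8 | (2R,4R)-2-[3-methoxy-4-(methoxymethoxy)-2-(3-methylbut-2-en-1-yl)phenyl]-5,7-bis(methoxymethoxy)-8-(3-methylbut-2-en-1-yl)-3,4-dihydro-2H-chromen-4-ol | COCOc1ccc([C@H]2C[C@@H](O)c3c(OCOC)cc(OCOC)c(CC=C(C)C)c3O2)c(CC=C(C)C)c1OC
F5 | step 6 | 1-bromo-2-iodo-3-methoxy-4-(methoxymethoxy)benzene | COCOc1ccc(Br)c(I)c1OC
F6 | step 3 | 5,7-bis(methoxymethoxy)-4H-chromen-4-one | O=c1ccoc2cc(OCOC)cc(OCOC)c12
F7 | step 3 | 8-iodo-5,7-bis(methoxymethoxy)-4H-chromen-4-one | O=c1ccoc2c(I)c(OCOC)cc(OCOC)c12
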